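**Retrosynthetic overview**
1. Target 26 ⇐ macrocyclic α-phosphono ester 25 (Horner–Wadsworth–Emmons methylenation with CH2O, last step) ⇐ Nozaki–Hiyama–Kishi closure of the 14-membered carbocycle at C12–C13 from iodoalkene aldehyde 24.
2. C1, C13 and C14 ⇐ iminium-catalysed Michael addition of trimethyl phosphonoacetate to an (E)-enal, made by Wittig two-carbon homologation of lactol 17.
3. C10–C12 ⇐ terminal oxirane 12 + 1-propynyllithium, then hydrozirconation–iodination.
4. C4, C5, C8, C9 and the tetrahydrofuran ⇐ farnesyl-derived dienoic acid 5: Shi epoxidation/lactonisation (C4, C5), then Sharpless epoxidation/5-exo cyclisation (C8, C9).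
5. Ring order: γ-lactone (temporary; masks C1 and the C4 hydroxyl) → tetrahydrofuran → 14-membered carbocycle.

Assumption: the SMILES is read as the (1S,4S,5R,8S,9R,11E,13S) isomer, with locants C1 (CH bearing the acrylate) → C2, C3 → C4 (tertiary carbinol) → C5–C8 (tetrahydrofuran, O between C5 and C8) → C9 (CHOAc) → C10 → C11=C12(Me) → C13 (CHOH) → C14; these locants are used for all intermediates, and 1, 13, 18 and 22 are bought.

**Step 1**
Reactants: 1 (2E,6E)-farnesyl acetate
Product: 3 (2E,6E)-10,11-epoxy-3,7,11-trimethyldodeca-2,6-dien-1-yl acetate (racemic oxirane), via bromohydrin 2 (not isolated)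
Conditions: NBS, THF/H2O (3:1), 0 °C; then DBU, rt
Reagents that add atoms: water, O
Why: van Tamelen terminal-selective bromohydrin formation (the distal trisubstituted alkene is the most exposed and the allylic-acetate alkene is deactivated) followed by Williamson ring closure gives the terminal oxirane, whose configuration is irrelevant because this carbon is cleaved next.

**Step 2**
Reactants: 3 (2E,6E)-10,11-epoxyfarnesyl acetate
Product: 4 (4E,8E)-10-acetoxy-4,8-dimethyldeca-4,8-dienal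
Conditions: H5IO6, THF/Et2O, 0 °C
Reagents that add atoms: none
Why: periodic acid hydrolyses the trisubstituted oxirane and cleaves the glycol (Malaprade cleavage) to the aldehyde that becomes C1, leaving both E-alkenes and the acetate intact.

**Step 3**
Reactants: 4 (4E,8E)-10-acetoxy-4,8-dimethyldeca-4,8-dienal
Product: 5 (4E,8E)-10-acetoxy-4,8-dimethyldeca-4,8-dienoic acid
Conditions: NaClO2, NaH2PO4, 2-methyl-2-butene, t-BuOH/H2O, 0 °C to rt
Reagents that add atoms: sodium chlorite, [Na+].[O-]Cl=O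
Why: Pinnick oxidation takes the aldehyde to the acid chemoselectively while 2-methyl-2-butene scavenges HOCl so the alkenes survive.

**Step 4**
Reactants: 5 (4E,8E)-10-acetoxy-4,8-dimethyldeca-4,8-dienoic acid
Product: 7 (5S)-5-[(1R,4E)-6-acetoxy-1-hydroxy-4-methylhex-4-en-1-yl]-5-methyldihydrofuran-2(3H)-one, via epoxy acid 6 (not isolated)
Conditions: Shi ketone (1,2:4,5-di-O-isopropylidene-β-D-erythro-2,3-hexodiulo-2,6-pyranose, 30 mol %), KHSO5 (as 2KHSO5·KHSO4·K2SO4), K2CO3, Bu4NHSO4, MeCN/(MeO)2CH2/aq. Na2B4O7 buffer pH 10.5, 0 °C; then citric acid to pH 3 and camphorsulfonic acid (cat.), CH2Cl2, rt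
Reagents that add atoms: potassium peroxymonosulfate, [K+].[O-]S(=O)(=O)OO
Why: Shi asymmetric epoxidation (chiral dioxirane, spiro transition state) attacks only the electron-rich C4=C5 alkene (C8=C9 is deactivated by the allylic acetate) to give the (4R,5R)-oxirane, and acid then drives 5-exo lactonisation of the carboxyl group at tertiary C4 with inversion, setting 4S and leaving the 5R carbinol.

**Step 5**
Reactants: 7 hydroxy lactone allylic acetate
Product: 8 (5S)-5-[(1R,4E)-1,6-dihydroxy-4-methylhex-4-en-1-yl]-5-methyldihydrofuran-2(3H)-one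
Conditions: K2CO3 (cat.), MeOH, 0 °C; aq. NH4Cl work-up
Reagents that add atoms: none
Why: base-catalysed transesterification removes the allylic acetate, and the γ-lactone re-closes on the mildly acidic work-up if it has opened.

**Step 6**
Reactants: 8 lactone allylic alcohol
Product: 10 (5S)-5-[(2R,5S)-5-[(1R)-1,2-dihydroxyethyl]-5-methyltetrahydrofuran-2-yl]-5-methyldihydrofuran-2(3H)-one, via epoxy alcohol 9 (not isolated)
Conditions: Ti(OiPr)4 (10 mol %), D-(−)-diethyl tartrate (12 mol %), t-BuOOH, 4 Å MS, CH2Cl2, −20 °C; then camphorsulfonic acid (10 mol %), rt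
Reagents that add atoms: tert-butyl hydroperoxide, CC(C)(C)OO
Why: Katsuki–Sharpless asymmetric epoxidation of the (E)-allylic alcohol with the D-tartrate gives the (8R,9R)-oxirane, and acid-catalysed 5-exo opening by the C5 hydroxyl at tertiary C8 with inversion closes the cis-tetrahydrofuran, setting 8S and keeping 9R.

**Step 7**
Reactants: 10 lactone tetrahydrofuran diol
Product: 12 (5S)-5-methyl-5-[(2R,5S)-5-methyl-5-[(2R)-oxiran-2-yl]tetrahydrofuran-2-yl]dihydrofuran-2(3H)-one, via primary tosylate 11 (not isolated)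
Conditions: TsCl, Et3N, Bu2SnO (2 mol %), CH2Cl2, 0 °C; then DBU, rt
Reagents that add atoms: none
Why: tin-acetal-catalysed tosylation takes only the primary hydroxyl of the 1,2-diol, and intramolecular Williamson displacement by the C9 oxygen gives the terminal oxirane with retention at C9.

**Step 8**
Reactants: 12 lactone tetrahydrofuran oxirane; 13 1-propynyllithium
Product: 14 (5S)-5-[(2R,5S)-5-[(1R)-1-hydroxypent-3-yn-1-yl]-5-methyltetrahydrofuran-2-yl]-5-methyldihydrofuran-2(3H)-one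
Conditions: BF3·OEt2, THF, −78 °C
Reagents that add atoms: none
Why: Yamaguchi–Hirao alkynylation opens the BF3-activated oxirane by SN2 attack at the unhindered CH2 (C10), the lactone being untouched at −78 °C, so C9 stays R.

**Step 9**
Reactants: 14 homopropargylic alcohol
Product: 16 (5S)-5-[(2R,5S)-5-[(1R,3E)-1-hydroxy-4-iodopent-3-en-1-yl]-5-methyltetrahydrofuran-2-yl]-5-methyldihydrofuran-2(3H)-one, via alkenylzirconocene 15 (not isolated)
Conditions: Cp2Zr(H)Cl (3 equiv), THF, rt to 40 °C; then I2, 0 °C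
Reagents that add atoms: iodine, II
Why: syn-hydrozirconation of the 2-alkyne with equilibration places zirconium on the less hindered methyl-bearing carbon (C12), and iodinolysis with retention gives the (E)-iodoalkene.

**Step 10**
Reactants: 16 lactone iodoalkene
Product: 17 (5S)-5-[(2R,5S)-5-[(1R,3E)-1-hydroxy-4-iodopent-3-en-1-yl]-5-methyltetrahydrofuran-2-yl]-5-methyltetrahydrofuran-2-ol (anomer mixture)
Conditions: i-Bu2AlH (2.2 equiv), CH2Cl2, −78 °C
Reagents that add atoms: none
Why: low-temperature partial reduction of the γ-lactone stops at the aluminium hemiacetal and gives the lactol, a masked C1 aldehyde.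

**Step 11**
Reactants: 17 lactol; 18 (triphenylphosphoranylidene)acetaldehyde
Product: 19 (2E,6S)-6-hydroxy-6-[(2R,5S)-5-[(1R,3E)-1-hydroxy-4-iodopent-3-en-1-yl]-5-methyltetrahydrofuran-2-yl]hept-2-enal
Conditions: toluene, 80 °C
Reagents that add atoms: none
Why: Wittig olefination of the open hydroxy-aldehyde form of the lactol with the stabilised formyl ylide gives the (E)-enal (C13, C14) and frees the tertiary C4 hydroxyl.

**Step 12**
Reactants: 19 dihydroxy enal
Product: 21 C9 acetate C4 trimethylsilyl ether of enal 19, via C9 acetate 20 (not isolated)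
Conditions: Ac2O, pyridine, DMAP (cat.), CH2Cl2, 0 °C; then N-(trimethylsilyl)imidazole, rt
Reagents that add atoms: acetic anhydride, CC(=O)OC(C)=O; N-(trimethylsilyl)imidazole, C[Si](C)(C)n1ccnc1
Why: nucleophilic-catalysed acylation takes only the secondary C9 hydroxyl, and silyl transfer then caps the tertiary C4 hydroxyl so it cannot undergo oxa-Michael addition to the enal in the next step.

**Step 13**
Reactants: 21 silylated acetoxy enal; 22 trimethyl phosphonoacetate
Product: 24 methyl (3S,6S)-6-[(2R,5S)-5-[(1R,3E)-1-acetoxy-4-iodopent-3-en-1-yl]-5-methyltetrahydrofuran-2-yl]-2-(dimethoxyphosphoryl)-6-hydroxy-3-(2-oxoethyl)heptanoate (C2 epimers), via silylated Michael adduct 23 (not isolated)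
Conditions: (R)-α,α-bis[3,5-bis(trifluoromethyl)phenyl]prolinol trimethylsilyl ether (20 mol %), CH2Cl2/EtOH (10:1), 0 °C to rt; then AcOH/THF/H2O (3:1:1), rt
Reagents that add atoms: none
Why: iminium-catalysed enantioselective Michael addition, in which the (R)-diarylprolinol silyl ether shields one face of the (E)-iminium ion so the phosphonoacetate carbon adds to C1 from the open face to give 1S; mild acid then removes the silyl ether.

**Step 14**
Reactants: 24 iodoalkene aldehyde
Product: 25 methyl 2-[(1S,4S,5R,8S,9R,11E,13S)-9-acetoxy-4,13-dihydroxy-4,8,12-trimethyl-5,8-epoxycyclotetradec-11-en-1-yl]-2-(dimethoxyphosphoryl)acetate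
Conditions: CrCl2 (10 equiv), NiCl2 (1 mol % of Cr), DMSO/THF (3:1), 2 mM, slow addition, rt
Reagents that add atoms: none
Why: Nozaki–Hiyama–Kishi macrocyclisation, in which zerovalent nickel inserts into the C–iodine bond and the alkenyl group passes to trivalent chromium and adds to the aldehyde with retention of the E-alkene; the 13S carbinol is set here under substrate control, which is a prediction that must be checked.

**Step 15**
Reactants: 25 macrocyclic α-phosphono ester
Product: 26 methyl 2-[(1S,4S,5R,8S,9R,11E,13S)-9-acetoxy-4,13-dihydroxy-4,8,12-trimethyl-5,8-epoxycyclotetradec-11-en-1-yl]acrylate (CNP0266699.4)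
Conditions: (CH2O)n, LiCl, DBU, MeCN, 0 °C to rt
Reagents that add atoms: formaldehyde (as paraformaldehyde), C=O
Why: Horner–Wadsworth–Emmons methylenation under Masamune–Roush conditions turns the α-phosphono ester into the α-methylene ester without disturbing the acetate, the hydroxyls or the stereocentres.

**Compound list**
1 | (2E,6E)-farnesyl acetate | CC(C)=CCC/C(C)=C/CC/C(C)=C/COC(C)=O | starting material
2 | (2E,6E)-10-bromo-11-hydroxy-3,7,11-trimethyldodeca-2,6-dien-1-yl acetate (racemic, not isolated) | CC(C)(O)C(Br)CC/C(C)=C/CC/C(C)=C/COC(C)=O | intermediate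
3 | (2E,6E)-10,11-epoxy-3,7,11-trimethyldodeca-2,6-dien-1-yl acetate (racemic oxirane) | CC1(C)OC1CC/C(C)=C/CC/C(C)=C/COC(C)=O | intermediate
4 | (4E,8E)-10-acetoxy-4,8-dimethyldeca-4,8-dienal | O=CCC/C(C)=C/CC/C(C)=C/COC(C)=O | intermediate
5 | (4E,8E)-10-acetoxy-4,8-dimethyldeca-4,8-dienoic acid | OC(=O)CC/C(C)=C/CC/C(C)=C/COC(C)=O | intermediate
6 | (4R,5R,8E)-10-acetoxy-4,5-epoxy-4,8-dimethyldec-8-enoic acid (not isolated) | OC(=O)CC[C@@]1(C)O[C@@H]1CC/C(C)=C/COC(C)=O | intermediate
7 | (5S)-5-[(1R,4E)-6-acetoxy-1-hydroxy-4-methylhex-4-en-1-yl]-5-methyldihydrofuran-2(3H)-one | O=C1CC[C@](C)(O1)[C@H](O)CC/C(C)=C/COC(C)=O | intermediate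
8 | (5S)-5-[(1R,4E)-1,6-dihydroxy-4-methylhex-4-en-1-yl]-5-methyldihydrofuran-2(3H)-one | O=C1CC[C@](C)(O1)[C@H](O)CC/C(C)=C/CO | intermediate
9 | (5S)-5-[(1R)-1-hydroxy-3-[(2R,3R)-3-(hydroxymethyl)-2-methyloxiran-2-yl]propyl]-5-methyldihydrofuran-2(3H)-one (not isolated) | O=C1CC[C@](C)(O1)[C@H](O)CC[C@@]2(C)O[C@@H]2CO | intermediate
10 | (5S)-5-[(2R,5S)-5-[(1R)-1,2-dihydroxyethyl]-5-methyltetrahydrofuran-2-yl]-5-methyldihydrofuran-2(3H)-one | O=C1CC[C@](C)(O1)[C@H]2CC[C@](C)(O2)[C@H](O)CO | intermediate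
11 | primary 4-toluenesulfonate of diol 10 (C10–OTs, C9–OH; not isolated) | O=C1CC[C@](C)(O1)[C@H]2CC[C@](C)(O2)[C@H](O)COS(=O)(=O)c3ccc(C)cc3 | intermediate
12 | (5S)-5-methyl-5-[(2R,5S)-5-methyl-5-[(2R)-oxiran-2-yl]tetrahydrofuran-2-yl]dihydrofuran-2(3H)-one | O=C1CC[C@](C)(O1)[C@H]2CC[C@](C)(O2)[C@H]3CO3 | intermediate
13 | 1-propynyllithium | [Li]C#CC | starting material
14 | (5S)-5-[(2R,5S)-5-[(1R)-1-hydroxypent-3-yn-1-yl]-5-methyltetrahydrofuran-2-yl]-5-methyldihydrofuran-2(3H)-one | O=C1CC[C@](C)(O1)[C@H]2CC[C@](C)(O2)[C@H](O)CC#CC | intermediate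
15 | (E)-C12 alkenyl chlorozirconocene from 14 (not isolated; hydroxyl drawn free, present as its zirconium alkoxide) | O=C1CC[C@](C)(O1)[C@H]2CC[C@](C)(O2)[C@H](O)C/C=C(\C)[Zr](Cl)(C3C=CC=C3)C3C=CC=C3 | intermediate
16 | (5S)-5-[(2R,5S)-5-[(1R,3E)-1-hydroxy-4-iodopent-3-en-1-yl]-5-methyltetrahydrofuran-2-yl]-5-methyldihydrofuran-2(3H)-one | O=C1CC[C@](C)(O1)[C@H]2CC[C@](C)(O2)[C@H](O)C/C=C(\C)I | intermediate
17 | lactol of 16 (anomer mixture) | OC1CC[C@](C)(O1)[C@H]2CC[C@](C)(O2)[C@H](O)C/C=C(\C)I | intermediate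
18 | (triphenylphosphoranylidene)acetaldehyde | O=CC=P(c1ccccc1)(c1ccccc1)c1ccccc1 | starting material
19 | (2E,6S)-6-hydroxy-6-[(2R,5S)-5-[(1R,3E)-1-hydroxy-4-iodopent-3-en-1-yl]-5-methyltetrahydrofuran-2-yl]hept-2-enal | O=C/C=C/CC[C@](C)(O)[C@H]1CC[C@](C)(O1)[C@H](O)C/C=C(\C)I | intermediate
20 | C9 acetate of 19 (not isolated) | O=C/C=C/CC[C@](C)(O)[C@H]1CC[C@](C)(O1)[C@H](OC(C)=O)C/C=C(\C)I | intermediate
21 | C9 acetate, C4 trimethylsilyl ether of 19 | O=C/C=C/CC[C@](C)(O[Si](C)(C)C)[C@H]1CC[C@](C)(O1)[C@H](OC(C)=O)C/C=C(\C)I | intermediate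
22 | trimethyl phosphonoacetate | COC(=O)CP(=O)(OC)OC | starting material
23 | C4 trimethylsilyl ether of 24 (1S; not isolated) | O=CC[C@H](CC[C@](C)(O[Si](C)(C)C)[C@H]1CC[C@](C)(O1)[C@H](OC(C)=O)C/C=C(\C)I)C(C(=O)OC)P(=O)(OC)OC | intermediate
24 | methyl (3S,6S)-6-[(2R,5S)-5-[(1R,3E)-1-acetoxy-4-iodopent-3-en-1-yl]-5-methyltetrahydrofuran-2-yl]-2-(dimethoxyphosphoryl)-6-hydroxy-3-(2-oxoethyl)heptanoate | O=CC[C@H](CC[C@](C)(O)[C@H]1CC[C@](C)(O1)[C@H](OC(C)=O)C/C=C(\C)I)C(C(=O)OC)P(=O)(OC)OC | intermediate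
25 | methyl 2-[(1S,4S,5R,8S,9R,11E,13S)-9-acetoxy-4,13-dihydroxy-4,8,12-trimethyl-5,8-epoxycyclotetradec-11-en-1-yl]-2-(dimethoxyphosphoryl)acetate | COC(=O)C(P(=O)(OC)OC)[C@H]1CC[C@](C)(O)[C@H]2CC[C@](C)(O2)[C@H](OC(C)=O)C/C=C(\C)[C@@H](O)C1 | intermediate
26 | methyl 2-[(1S,4S,5R,8S,9R,11E,13S)-9-acetoxy-4,13-dihydroxy-4,8,12-trimethyl-5,8-epoxycyclotetradec-11-en-1-yl]acrylate | C=C(C(=O)OC)[C@H]1CC[C@](C)(O)[C@H]2CC[C@](C)(O2)[C@H](OC(C)=O)C/C=C(\C)[C@@H](O)C1 | target

**Totals**
Total step count: 15. Longest linear sequence: 15 steps (from 1).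

**Steps most likely to fail, with fallbacks**

Step 14 (macrocyclisation; the C13 configuration is not reagent-controlled). The fallback sets out from 24 and comes back at 25. The cyclisation is run as above. The mixture of 25 and the 13R epimer F6 is then oxidised with Dess–Martin periodinane (CH2Cl2, NaHCO3) to the macrocyclic enone F7. F7 is reduced with the (R)-B-methyl oxazaborolidine derived from diphenylprolinol and BH3·SMe2 (THF, −40 °C). This Corey–Bakshi–Shibata reduction treats the alkenyl group as the large substituent and delivers the 13S alcohol 25 under reagent control.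

Step 13 (the phosphonoacetate is a weak carbon acid and the enal is hindered). The fallback sets out from 21 and comes back at 26.
- Allyl methyl malonate is added to 21 with the same pyrrolidine catalyst in EtOH to give the silylated malonate adduct F2.
- AcOH/THF/H2O gives the aldehyde malonate F3.
- CrCl2/NiCl2 cyclisation as in step 14 gives the macrocyclic allyl methyl malonate F4.
- Pd(PPh3)4 and morpholine in THF remove the allyl group to give the malonic half-acid F5.
- Warming F5 with paraformaldehyde in the same flask (Mannich reaction, then decarboxylative elimination) gives 26 directly.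

Step 11 (the lactol is mostly closed and the formyl ylide is sluggish and can homologate twice). The fallback sets out from 17 and comes back at 19. Lactol 17 is methylenated with Ph3P=CH2 (from Ph3PCH3Br and KOt-Bu, THF, 0 °C to rt) to give the terminal alkene diol F1. Cross-metathesis of F1 with crotonaldehyde, using the second-generation Grubbs catalyst RuCl2(=CHPh)(H2IMes)(PCy3) in CH2Cl2 at 40 °C, gives the (E)-enal 19. The trisubstituted iodoalkene does not take part.

**Further compounds**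
F1 | step 11 | (2S)-2-[(2R,5S)-5-[(1R,3E)-1-hydroxy-4-iodopent-3-en-1-yl]-5-methyltetrahydrofuran-2-yl]hex-5-en-2-ol | C=CCC[C@](C)(O)[C@H]1CC[C@](C)(O1)[C@H](O)C/C=C(\C)I
F2 | step 13 | allyl methyl malonate analogue of 23 (1S, C4 trimethylsilyl ether) | O=CC[C@H](CC[C@](C)(O[Si](C)(C)C)[C@H]1CC[C@](C)(O1)[C@H](OC(C)=O)C/C=C(\C)I)C(C(=O)OC)C(=O)OCC=C
F3 | step 13 | allyl methyl malonate analogue of 24 (1S, free C4 hydroxyl) | O=CC[C@H](CC[C@](C)(O)[C@H]1CC[C@](C)(O1)[C@H](OC(C)=O)C/C=C(\C)I)C(C(=O)OC)C(=O)OCC=C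
F4 | step 13 | allyl methyl 2-[(1S,4S,5R,8S,9R,11E,13S)-9-acetoxy-4,13-dihydroxy-4,8,12-trimethyl-5,8-epoxycyclotetradec-11-en-1-yl]malonate | COC(=O)C(C(=O)OCC=C)[C@H]1CC[C@](C)(O)[C@H]2CC[C@](C)(O2)[C@H](OC(C)=O)C/C=C(\C)[C@@H](O)C1
F5 | step 13 | 2-[(1S,4S,5R,8S,9R,11E,13S)-9-acetoxy-4,13-dihydroxy-4,8,12-trimethyl-5,8-epoxycyclotetradec-11-en-1-yl]-3-methoxy-3-oxopropanoic acid | COC(=O)C(C(O)=O)[C@H]1CC[C@](C)(O)[C@H]2CC[C@](C)(O2)[C@H](OC(C)=O)C/C=C(\C)[C@@H](O)C1
F6 | step 14 | 13R epimer of 25 | COC(=O)C(P(=O)(OC)OC)[C@H]1CC[C@](C)(O)[C@H]2CC[C@](C)(O2)[C@H](OC(C)=O)C/C=C(\C)[C@H](O)C1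
F7 | step 14 | C13 ketone (11E-enone) corresponding to 25 | COC(=O)C(P(=O)(OC)OC)[C@H]1CC[C@](C)(O)[C@H]2CC[C@](C)(O2)[C@H](OC(C)=O)C/C=C(\C)C(=O)C1
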